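## Structural features

The target is a 2-aryl-3-(hydroxymethyl)-2,3-dihydrobenzofuran, a phenylcoumaran of the 8–5′ neolignan type. Ring A, the benzo ring, carries a methoxy group at C7 next to the ring oxygen and a 2-(methoxycarbonyl)ethyl chain at C5, para to O1; ring B, a 4-hydroxy-3,5-dimethoxyphenyl group, sits on C2, and C3 carries the hydroxymethyl carbon C9. The only stereocentres are the adjacent C2 (S) and C3 (R), with ring B and C9 trans across the C2–C3 bond. C2 is benzylic to an electron-rich ring, para-related to a free phenol and bound to an aryloxy leaving group, so acid can ionise it and a ring B phenoxide can open the C2–O1 bond through a para-quinone methide; the methyl ester limits the use of hydride reagents and hydroxide. The real difficulty is to fix the absolute configuration of the C2/C3 pair and to close the ring without passing through a cation or quinone methide at C2. The feature used here is that O1 bridges the sp3 carbon C2 and the aromatic carbon C7a: if the ring is closed at O1–C7a, the C2–O bond can be made earlier as the carbinol of an open-chain aldol, and a syn C2/C3 pair becomes the trans ring with no event at C2. C7a is also the carbon that bears the phenolic oxygen in a ferulate-derived ring A, so that oxygen can first direct a Claisen rearrangement to C3a and then, as a triflate, act as the leaving group. The C9 oxygen is five atoms from C7a just as the C2 oxygen is, so only the C2 hydroxyl may be free when the ring is closed.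

## Logic of the disconnections

**20 from 19.** The two O–Si bonds (ring B phenol oxygen and O9) are cut. Both oxygens must be masked during ring closure: a free ring B phenol would compete as a nucleophile and, as a phenoxide para to C2, would labilise the C2–O bond, and O9 could close an isomeric ring. The same triisopropylsilyl group on both keeps the end game to one operation. The forward step must remove both without a basic phenoxide stage and without touching the methyl ester.

**19 from 18.** Only the O1–C7a bond is cut. The ring disappears and the two stereocentres become those of an open-chain 2-aryl-1,3-diol derivative, while the C2–O bond stays. Cutting here and not at O1–C2 means ring formation cannot alter C2, so the relative configuration is decided entirely by the earlier aldol. The forward step needs a C–O coupling that outpaces β-hydride elimination of a benzylic alkoxide and accepts a doubly ortho-substituted aryl triflate. As a design consequence O9 carries triisopropylsilyl rather than a smaller silyl group, because 1,3-silyl migration to the C2 alkoxide would free O9 to close the wrong five-membered ring.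

**18 from 17.** The O9–Si bond is cut. This gives a diol whose hydroxyls differ as primary and hindered secondary benzylic; the forward silylation relies on that steric difference.

**17 from 16.** C9 is returned to the acyl oxidation level, restoring its C–N bond to the auxiliary. Reduction is placed before ring closure on purpose: a β-hydroxy imide with an α-aryl group would be open to retro-aldol cleavage and α-epimerisation under hot carbonate, and the diol is not. The forward reduction must single out the imide carbonyl from the methyl ester and spare the aryl triflate.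

**16 from 11 and 13.** The C2–C3 bond is cut, giving two halves of similar size and creating both stereocentres in one auxiliary-controlled step. The triflate is already present in 11, so no phenol protecting group, no hydrogenolysis beside an electron-rich benzylic alcohol and no late triflation next to a free carbinol are needed; this saves two steps over a benzyl-ether variant. The forward aldol must give the syn pair in the (2S,3S) sense of 16, which calls for a Z enolate, a closed transition state and the (S)-configured auxiliary.

**13 from 12.** The phenolic O–Si bond is cut, leading to a commercial aldehyde. The forward silylation must cope with a phenol flanked by two methoxy groups.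

**11 from 8 and 9.** The N–C(acyl) bond is cut, separating the auxiliary from an arylacetic acid. The forward acylation must avoid strong base because of the methyl ester and the triflate.

**8 from 5.** The terminal C=C bond of the allyl group is cut with loss of one carbon. The allyl group is the form in which a two-carbon chain can be placed regiospecifically on the future C3a. The oxidant must spare ring A, which the electron-withdrawing triflate helps to ensure.

**5 from 4.** The O–S bond is cut, giving a phenol. The forward triflation is unambiguous because no other hydroxyl is present.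

**4 from 3, and 3 from 1 and 2.** The bond between the future C3a and the allyl group is cut by a sigmatropic transposition to an O-allyl ether, and then the O–allyl bond is cut. Regiochemistry is fixed by the substrate: of the positions ortho and para to the phenol oxygen of 1, only one is unsubstituted.

## Other disconnections considered

**Alternative 1:** The cut removes O1–C2 and C3–C9 together. The (E)-2-hydroxystilbene A1, with C5 held as a dioxolane-masked aldehyde and ring B as its benzyl ether, would be treated with Pd(OCOCF3)2, a chiral bisoxazoline, CO, methanol and benzoquinone. The phenol would add to the alkene activated by divalent palladium, the C3-bound alkylpalladium would insert CO, and methanolysis would release the trans ester A2.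

- In its favour: the heterocycle and C9 arrive in one operation, and A1 is a flat molecule that a Wittig or Heck reaction would assemble quickly. The source of chirality is a catalyst and not a stoichiometric auxiliary; on this point the alternative is the better plan. The C3 ester of A2 is epimerisable, so the trans arrangement could be reinforced thermodynamically.
- Against it: the closure is a 5-endo attack on a 1,2-diaryl alkene, whereas the well-developed enantioselective phenol oxypalladations are 5-exo closures onto allyl side chains. Anti-oxypalladation of the E-alkene, which is what places palladium trans to ring B, also places it syn to H2, so β-hydride elimination with aromatisation of the new ring would compete directly with CO insertion. CO and a quinone oxidant with an electron-rich stilbene add handling and side-reaction concerns.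
- After the key step, A2 still needs reduction of the C3 ester, acetal hydrolysis, olefination to build the propanoate, and hydrogenation with debenzylation. That is about four operations against one in the chosen plan, and it is forced because a side-chain ester could not be told apart from the C3 ester.
- Comparison: total length would be similar, so step economy is about equal. The chosen plan is stronger on mechanistic security, because its stereo-determining step and its ring-forming step each have close precedent and are separated from one another.

**Alternative 2:** The cut removes C2–C3 and O1–C2. Ring A would be supplied as the sulfone A3, which carbonate base would convert by loss of sulfinate into the ortho-quinone methide A4. Ring B and C2 would be supplied as the C2-symmetric sulfonium salt A5, with the enantiomer chosen to deliver the configuration of A7. Its ylide A6 would add to the methide carbon of A4 and the phenoxide would then displace the sulfur group to give A7.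

- In its favour: this is the most convergent of the four plans. Two fragments of equal size give both ring bonds and both stereocentres in one step, with the propanoate in place throughout. The trans ring follows from SN2 closure of the anti betaine, so on relative configuration it is the equal of the chosen plan. On convergence and probable step count it is the better plan.
- Against it: A4 carries C9 as a CH2OSi group with hydrogens next to the methide carbon, so a 1,5-hydrogen shift would compete with capture by A6. The absolute configuration of both centres would rest on one reagent-controlled facial discrimination on a planar, short-lived acceptor, whereas the aldol of the chosen plan uses a transition state of well-established sense. The electron-rich benzylic C–S bond of A5 is prone to heterolysis.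
- After the key step, A7 needs two deprotections, one of them a hydrogenolysis next to the benzylic C2–O1 bond, against a single fluoride step in the chosen plan.
- Comparison: the alternative wins on brevity; the chosen plan wins on predictability of the absolute configuration and on a gentler end game.

**Alternative 3:** The cut removes C3–C3a. The 2,3-trans flavan-3-yl mesylate A8, of (2R,3S) catechin-type configuration, would be solvolysed in buffered aqueous medium. The C4–C4a bond is anti-periplanar to the equatorial C3–O bond, so ring A would shift from C4 to C3 through a phenonium ion with inversion at C3, and water would open the bridged ion at the old C4 to give A9 with a free CH2OH.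

- In its favour: the step is stereospecific, mapping the trans-diequatorial flavan onto the trans dihydrobenzofuran with C2 untouched; on stereochemical fidelity it is the equal of the chosen plan. C9 appears unprotected, which is better than the chosen plan. The end game is a single pivalate methanolysis, equal to the chosen plan. A8 could in principle be reached through a catalytic asymmetric dihydroxylation.
- Against it: ring A here lacks the 5,7-dioxygenation that makes catechin-type rings migrate readily. The migrating carbon is activated only by O1 ortho to it, the C8 methoxy group being meta. The ring oxygen is equally anti-periplanar to the leaving group and could shift from C2 to C3, a path that an electron-rich ring B would encourage and that the pivalate in A8 is meant to damp. Elimination is a further competitor.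
- Comparison: A8 itself would need a longer synthesis than the whole of the chosen route up to its key step, so the alternative is poorer on step economy. The chosen key step leaves both stereocentres untouched, while this one inverts C3 through a cationic intermediate whose partitioning depends on the substrate.

Key step: step 10

Assumption on the chemistry: the dibutylboron Z enolate of the arylacetyl imide 11 is taken to react through the same closed chair transition state and with the same facial sense as the enolates of simple propionyl imides.

## Route

Step 1
Reactants: 1 methyl 3-(4-hydroxy-3-methoxyphenyl)propanoate; 2 allyl bromide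
Product: 3 methyl 3-[3-methoxy-4-(prop-2-en-1-yloxy)phenyl]propanoate
Conditions: K2CO3, acetone, reflux
Reagents that add atoms: none
Why: Williamson ether synthesis; the phenoxide is alkylated by the allylic bromide under conditions that leave the methyl ester alone.

Step 2
Reactants: 3 methyl 3-[3-methoxy-4-(prop-2-en-1-yloxy)phenyl]propanoate
Product: 4 methyl 3-[4-hydroxy-3-methoxy-5-(prop-2-en-1-yl)phenyl]propanoate
Conditions: PhNEt2, 200 °C
Reagents that add atoms: none
Why: Aromatic Claisen rearrangement, a [3,3]-sigmatropic shift followed by tautomerisation of the transient dienone; the allyl group can only go to the single free ortho carbon, since the other ortho position carries the methoxy group and the para position the side chain.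

Step 3
Reactants: 4 methyl 3-[4-hydroxy-3-methoxy-5-(prop-2-en-1-yl)phenyl]propanoate
Product: 5 methyl 3-[3-methoxy-5-(prop-2-en-1-yl)-4-(trifluoromethylsulfonyloxy)phenyl]propanoate
Conditions: Tf2O, pyridine, CH2Cl2, 0 °C
Reagents that add atoms: trifluoromethanesulfonic anhydride, O=S(=O)(OS(=O)(=O)C(F)(F)F)C(F)(F)F
Why: Sulfonylation of the phenol to the aryl triflate. Installed now, the triflate protects the phenol for the next six steps, deactivates ring A toward ozone and is the leaving group of the key step.

Step 4
Reactants: 5 methyl 3-[3-methoxy-5-(prop-2-en-1-yl)-4-(trifluoromethylsulfonyloxy)phenyl]propanoate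
Product: 8 2-[3-methoxy-5-(3-methoxy-3-oxopropyl)-2-(trifluoromethylsulfonyloxy)phenyl]acetic acid, via ozonide 6 (not isolated), via arylacetaldehyde 7 (not isolated)
Conditions: O3, CH2Cl2, −78 °C; PPh3, −78 °C to rt; then NaClO2, NaH2PO4, 2-methyl-2-butene, t-BuOH/H2O, 0 °C to rt
Reagents that add atoms: ozone, [O-][O+]=O; sodium chlorite, [Na+].[O-]Cl=O
Why: Ozonolysis of the terminal alkene with reductive work-up, then Pinnick oxidation of the crude aldehyde. The triflate-bearing ring is far less reactive toward ozone than the monosubstituted alkene, and buffered chlorite with a hypochlorite scavenger oxidises only the aldehyde.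

Step 5
Reactants: 8 2-[3-methoxy-5-(3-methoxy-3-oxopropyl)-2-(trifluoromethylsulfonyloxy)phenyl]acetic acid; 9 (S)-4-benzyloxazolidin-2-one
Product: 11 (S)-4-benzyl-3-{2-[3-methoxy-5-(3-methoxy-3-oxopropyl)-2-(trifluoromethylsulfonyloxy)phenyl]acetyl}oxazolidin-2-one, via mixed pivalic anhydride 10 (not isolated)
Conditions: PivCl, Et3N, THF, −20 °C; then LiCl, 9, −20 °C to rt
Reagents that add atoms: none
Why: N-Acylation of the Evans auxiliary through a mixed anhydride; LiCl and Et3N make the oxazolidinone nucleophilic enough to attack the less hindered arylacetyl carbonyl, so no strong base meets the methyl ester or the triflate. The pivaloyl group is present only in 10 and leaves as pivalate.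

Step 6
Reactants: 12 syringaldehyde
Product: 13 3,5-dimethoxy-4-(triisopropylsilyloxy)benzaldehyde
Conditions: TIPSCl, imidazole, DMF, rt to 40 °C
Reagents that add atoms: chlorotriisopropylsilane, CC(C)[Si](Cl)(C(C)C)C(C)C
Why: Silylation of a phenol. The bulky triisopropylsilyl ether is chosen because it must later survive borohydride and hot Cs2CO3.

Step 7
Reactants: 11 (S)-4-benzyl-3-{2-[3-methoxy-5-(3-methoxy-3-oxopropyl)-2-(trifluoromethylsulfonyloxy)phenyl]acetyl}oxazolidin-2-one; 13 3,5-dimethoxy-4-(triisopropylsilyloxy)benzaldehyde
Product: 16 (S)-4-benzyl-3-{(2S,3S)-3-[3,5-dimethoxy-4-(triisopropylsilyloxy)phenyl]-3-hydroxy-2-[3-methoxy-5-(3-methoxy-3-oxopropyl)-2-(trifluoromethylsulfonyloxy)phenyl]propanoyl}oxazolidin-2-one, via boron Z-enolate 14 (not isolated), via boron aldolate 15 (not isolated)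
Conditions: Bu2BOTf, i-Pr2NEt, CH2Cl2, −78 to 0 °C; 13, −78 to 0 °C; then pH 7 buffer, MeOH, 30% H2O2, 0 °C
Reagents that add atoms: none
Why: Evans syn aldol reaction. Soft enolisation gives the Z enolate 14, which adds to 13 through a closed chair (Zimmerman–Traxler) transition state with the aldehyde on the enolate face away from the benzyl group; this sets the future C3 (α-carbon, S) and C2 (carbinol, S) together as the syn pair. Oxidative work-up cleaves the boron aldolate 15; the dibutylboron unit is present only in 14 and 15.

Step 8
Reactants: 16 (S)-4-benzyl-3-{(2S,3S)-3-[3,5-dimethoxy-4-(triisopropylsilyloxy)phenyl]-3-hydroxy-2-[3-methoxy-5-(3-methoxy-3-oxopropyl)-2-(trifluoromethylsulfonyloxy)phenyl]propanoyl}oxazolidin-2-one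
Product: 17 methyl 3-{3-[(1S,2R)-1-[3,5-dimethoxy-4-(triisopropylsilyloxy)phenyl]-1,3-dihydroxypropan-2-yl]-5-methoxy-4-(trifluoromethylsulfonyloxy)phenyl}propanoate
Conditions: NaBH4, THF/H2O (4:1), 0 °C to rt
Reagents that add atoms: none
Why: Reductive removal of the Evans auxiliary with borohydride; the activated exocyclic imide carbonyl is reduced through the aldehyde to the primary alcohol at a temperature at which NaBH4 leaves the methyl ester and the aryl triflate alone, and 9 is released for recovery. No stereocentre is touched; the descriptor of the aryl-bearing carbon changes from S to R only because CH2OH ranks below the carbinol carbon.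

Step 9
Reactants: 17 methyl 3-{3-[(1S,2R)-1-[3,5-dimethoxy-4-(triisopropylsilyloxy)phenyl]-1,3-dihydroxypropan-2-yl]-5-methoxy-4-(trifluoromethylsulfonyloxy)phenyl}propanoate
Product: 18 methyl 3-{3-[(1S,2R)-1-[3,5-dimethoxy-4-(triisopropylsilyloxy)phenyl]-1-hydroxy-3-(triisopropylsilyloxy)propan-2-yl]-5-methoxy-4-(trifluoromethylsulfonyloxy)phenyl}propanoate
Conditions: TIPSCl, imidazole, DMAP (cat.), CH2Cl2, 0 °C to rt
Reagents that add atoms: chlorotriisopropylsilane, CC(C)[Si](Cl)(C(C)C)C(C)C
Why: Regioselective silyl ether formation; the bulky chlorosilane reacts with the primary C9 hydroxyl and not with the hindered secondary benzylic one. Triisopropylsilyl is preferred to tert-butyldimethylsilyl here because it resists 1,3 oxygen-to-oxygen migration under the basic conditions of step 10.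

Step 10
Reactants: 18 methyl 3-{3-[(1S,2R)-1-[3,5-dimethoxy-4-(triisopropylsilyloxy)phenyl]-1-hydroxy-3-(triisopropylsilyloxy)propan-2-yl]-5-methoxy-4-(trifluoromethylsulfonyloxy)phenyl}propanoate
Product: 19 methyl 3-[(2S,3R)-2-[3,5-dimethoxy-4-(triisopropylsilyloxy)phenyl]-7-methoxy-3-[(triisopropylsilyloxy)methyl]-2,3-dihydro-1-benzofuran-5-yl]propanoate
Conditions: Pd2(dba)3 (2.5 mol %), t-BuBrettPhos (6 mol %), Cs2CO3, toluene, 80 °C
Reagents that add atoms: none
Why: Buchwald–Hartwig-type intramolecular C–O cross-coupling (palladium-catalysed etherification of an aryl sulfonate by a secondary alcohol), a known way to 2-substituted dihydrobenzofurans. Zerovalent palladium carrying the bulky biarylphosphine adds oxidatively into the C7a–OTf bond; the C2 hydroxyl binds to the divalent arylpalladium centre and is deprotonated by Cs2CO3, giving a six-membered oxapalladacycle (Pd, C7a, C3a, C3, C2, O). C–O reductive elimination from this palladacycle forms O1–C7a and closes the five-membered ring, formally a 5-exo closure at the sp2 carbon C7a with the departing triflate outside the ring, and returns zerovalent palladium. No stereocentre is created: the C2–O bond and the bonds at C3 made in the aldol are never broken, so the syn C2/C3 pair of 18 passes with retention into the trans ring of 19. Reductive elimination must outrun β-hydride elimination of the benzylic alkoxide and S–O cleavage of the triflate, which the very bulky ligand, the mild carbonate base and anhydrous toluene are chosen to secure. The C2 oxygen must be the only nucleophile, which holds because the ring B phenol and the C9 hydroxyl, itself five atoms from C7a, are both non-migrating triisopropylsilyl ethers. The ortho methoxy group and the branched ortho side chain slow oxidative addition, which is why a triflate is paired with an electron-rich dialkylbiarylphosphine.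

Step 11
Reactants: 19 methyl 3-[(2S,3R)-2-[3,5-dimethoxy-4-(triisopropylsilyloxy)phenyl]-7-methoxy-3-[(triisopropylsilyloxy)methyl]-2,3-dihydro-1-benzofuran-5-yl]propanoate
Product: 20 methyl 3-[(2S,3R)-2-(4-hydroxy-3,5-dimethoxyphenyl)-3-(hydroxymethyl)-7-methoxy-2,3-dihydro-1-benzofuran-5-yl]propanoate
Conditions: TBAF, AcOH, THF, 0 °C to rt
Reagents that add atoms: none
Why: Fluoride-induced cleavage of both silyl ethers, driven by formation of the Si–F bond. Acetic acid keeps the liberated ring B phenol protonated, which shuts off phenoxide-triggered opening of the C2–O1 bond through a para-quinone methide and protects the methyl ester from basic cleavage; neither stereocentre is involved.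

## Compound list

1 | methyl 3-(4-hydroxy-3-methoxyphenyl)propanoate (methyl dihydroferulate) | COC(=O)CCc1ccc(O)c(OC)c1 | starting material
2 | allyl bromide | C=CCBr | starting material
3 | methyl 3-[3-methoxy-4-(prop-2-en-1-yloxy)phenyl]propanoate | COC(=O)CCc1ccc(OCC=C)c(OC)c1 | intermediate
4 | methyl 3-[4-hydroxy-3-methoxy-5-(prop-2-en-1-yl)phenyl]propanoate | COC(=O)CCc1cc(CC=C)c(O)c(OC)c1 | intermediate
5 | methyl 3-[3-methoxy-5-(prop-2-en-1-yl)-4-(trifluoromethylsulfonyloxy)phenyl]propanoate | COC(=O)CCc1cc(CC=C)c(OS(=O)(=O)C(F)(F)F)c(OC)c1 | intermediate
6 | methyl 3-[3-methoxy-5-(1,2,4-trioxolan-3-ylmethyl)-4-(trifluoromethylsulfonyloxy)phenyl]propanoate (ozonide, racemic at the ring carbon) | COC(=O)CCc1cc(CC2OCOO2)c(OS(=O)(=O)C(F)(F)F)c(OC)c1 | intermediate (not isolated)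
7 | methyl 3-[3-methoxy-5-(2-oxoethyl)-4-(trifluoromethylsulfonyloxy)phenyl]propanoate | COC(=O)CCc1cc(CC=O)c(OS(=O)(=O)C(F)(F)F)c(OC)c1 | intermediate (not isolated)
8 | 2-[3-methoxy-5-(3-methoxy-3-oxopropyl)-2-(trifluoromethylsulfonyloxy)phenyl]acetic acid | COC(=O)CCc1cc(CC(=O)O)c(OS(=O)(=O)C(F)(F)F)c(OC)c1 | intermediate
9 | (S)-4-benzyloxazolidin-2-one | O=C1N[C@@H](Cc2ccccc2)CO1 | starting material
10 | mixed anhydride of 8 with pivalic acid | COC(=O)CCc1cc(CC(=O)OC(=O)C(C)(C)C)c(OS(=O)(=O)C(F)(F)F)c(OC)c1 | intermediate (not isolated)
11 | (S)-4-benzyl-3-{2-[3-methoxy-5-(3-methoxy-3-oxopropyl)-2-(trifluoromethylsulfonyloxy)phenyl]acetyl}oxazolidin-2-one | COC(=O)CCc1cc(CC(=O)N2[C@@H](Cc3ccccc3)COC2=O)c(OS(=O)(=O)C(F)(F)F)c(OC)c1 | intermediate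
12 | syringaldehyde (4-hydroxy-3,5-dimethoxybenzaldehyde) | COc1cc(C=O)cc(OC)c1O | starting material
13 | 3,5-dimethoxy-4-(triisopropylsilyloxy)benzaldehyde | COc1cc(C=O)cc(OC)c1O[Si](C(C)C)(C(C)C)C(C)C | intermediate
14 | (Z)-dibutylboron enolate of 11 | CCCCB(CCCC)O/C(=C\c1cc(CCC(=O)OC)cc(OC)c1OS(=O)(=O)C(F)(F)F)N1[C@@H](Cc2ccccc2)COC1=O | intermediate (not isolated)
15 | O-dibutylboryl derivative of 16 (boron aldolate, 2S,3S) | COC(=O)CCc1cc(OC)c(OS(=O)(=O)C(F)(F)F)c(c1)[C@H](C(=O)N1[C@@H](Cc2ccccc2)COC1=O)[C@H](OB(CCCC)CCCC)c1cc(OC)c(O[Si](C(C)C)(C(C)C)C(C)C)c(OC)c1 | intermediate (not isolated)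
16 | (S)-4-benzyl-3-{(2S,3S)-3-[3,5-dimethoxy-4-(triisopropylsilyloxy)phenyl]-3-hydroxy-2-[3-methoxy-5-(3-methoxy-3-oxopropyl)-2-(trifluoromethylsulfonyloxy)phenyl]propanoyl}oxazolidin-2-one | COC(=O)CCc1cc(OC)c(OS(=O)(=O)C(F)(F)F)c(c1)[C@H](C(=O)N1[C@@H](Cc2ccccc2)COC1=O)[C@H](O)c1cc(OC)c(O[Si](C(C)C)(C(C)C)C(C)C)c(OC)c1 | intermediate
17 | methyl 3-{3-[(1S,2R)-1-[3,5-dimethoxy-4-(triisopropylsilyloxy)phenyl]-1,3-dihydroxypropan-2-yl]-5-methoxy-4-(trifluoromethylsulfonyloxy)phenyl}propanoate | COC(=O)CCc1cc(OC)c(OS(=O)(=O)C(F)(F)F)c(c1)[C@H](CO)[C@H](O)c1cc(OC)c(O[Si](C(C)C)(C(C)C)C(C)C)c(OC)c1 | intermediate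
18 | methyl 3-{3-[(1S,2R)-1-[3,5-dimethoxy-4-(triisopropylsilyloxy)phenyl]-1-hydroxy-3-(triisopropylsilyloxy)propan-2-yl]-5-methoxy-4-(trifluoromethylsulfonyloxy)phenyl}propanoate | COC(=O)CCc1cc(OC)c(OS(=O)(=O)C(F)(F)F)c(c1)[C@H](CO[Si](C(C)C)(C(C)C)C(C)C)[C@@H](c1cc(OC)c(O[Si](C(C)C)(C(C)C)C(C)C)c(OC)c1)O | intermediate
19 | methyl 3-[(2S,3R)-2-[3,5-dimethoxy-4-(triisopropylsilyloxy)phenyl]-7-methoxy-3-[(triisopropylsilyloxy)methyl]-2,3-dihydro-1-benzofuran-5-yl]propanoate | COC(=O)CCc1cc(OC)c2c(c1)[C@H](CO[Si](C(C)C)(C(C)C)C(C)C)[C@@H](c1cc(OC)c(O[Si](C(C)C)(C(C)C)C(C)C)c(OC)c1)O2 | intermediate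
20 | methyl 3-[(2S,3R)-2-(4-hydroxy-3,5-dimethoxyphenyl)-3-(hydroxymethyl)-7-methoxy-2,3-dihydro-1-benzofuran-5-yl]propanoate | COC(=O)CCc1cc(OC)c2c(c1)[C@H](CO)[C@@H](c1cc(OC)c(O)c(OC)c1)O2 | target

## Step count and least certain steps

Total: 11 steps. Longest linear sequence: 10 steps (1 to 3, 4, 5, 8, 11, 16, 17, 18, 19, 20); step 6 is a one-step branch.

**Step 10 (key step).** Most likely to go wrong: β-hydride elimination from the palladium alkoxide, which would oxidise C2 and reduce off the triflate, and slow oxidative addition into the doubly ortho-substituted, electron-rich triflate, which would let S–O cleavage by carbonate take over. Fallback: closure at O1–C7a is given up and the ring is closed at O1–C2 under thermodynamic control, setting out from 18 and coming back at 19. Miyaura borylation of 18 (B2pin2, Pd(dppf)Cl2, KOAc, dioxane, 80 °C) would give the aryl pinacol boronate F1. Oxidation of the C–B bond with NaBO3·4H2O in THF/H2O would give the phenol F2. Catalytic camphorsulfonic acid in CH2Cl2 (0 °C to rt) would then ionise the benzylic carbinol, and capture of the cation by the neighbouring phenol should give the more stable trans ring of 19. In this variant C3, set by the aldol, is the only controlling centre and C2 is re-formed; the price is exposure of C2 to ionisation, with E1 loss of the C3 proton as the main hazard.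

**Step 7.** Most likely to go wrong: erosion of the syn/anti ratio through reversible aldolisation, since the electron-rich aldehyde departs easily in a retro-aldol, together with incomplete conversion of a crowded ortho-substituted enolate. Fallback: the carbinol centre is set by reduction instead of by the aldol transition state, setting out from crude 16 mixed with its carbinol epimer F3 and coming back at 16. Dess–Martin periodinane (CH2Cl2, NaHCO3, 0 °C) would converge both on the β-keto imide F4, whose α-centre is shielded from enolisation by allylic 1,3-strain. Zn(BH4)2 (CH2Cl2/Et2O, −20 °C) would then deliver hydride to the chelated ketone anti to the α-aryl group, giving the syn carbinol 16.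

**Step 8.** Most likely to go wrong: loss of chemoselectivity by hydride attack on the methyl ester, or retro-aldol fragmentation in the basic aqueous borohydride medium before reduction. Fallback: hydrolysis followed by a reductant that prefers acids over esters, setting out from 16 and coming back at 17. LiOH/H2O2 (THF/H2O, 0 °C) would cleave the exocyclic imide carbonyl to the β-hydroxy acid F5 with release of the auxiliary. BH3·SMe2 (THF, 0 °C) would then reduce the carboxylic acid in preference to the methyl ester to give 17.

**Step 4.** Most likely to go wrong: attack of ozone on the methoxy-substituted ring and self-condensation of the enolisable arylacetaldehyde between the two stages. Fallback: a staged glycol-cleavage route through a stable, storable intermediate, setting out from 5 and coming back at 7. Dihydroxylation with K2OsO4·2H2O (cat.) and N-methylmorpholine N-oxide in acetone/H2O would give the diol F6. NaIO4 in THF/H2O would release the aldehyde 7 only when needed, and 7 would be oxidised at once to 8 as in step 4.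

## Further compounds

F1 | step 10 | methyl 3-{3-[(1S,2R)-1-[3,5-dimethoxy-4-(triisopropylsilyloxy)phenyl]-1-hydroxy-3-(triisopropylsilyloxy)propan-2-yl]-5-methoxy-4-(4,4,5,5-tetramethyl-1,3,2-dioxaborolan-2-yl)phenyl}propanoate | COC(=O)CCc1cc(OC)c(B2OC(C)(C)C(C)(C)O2)c(c1)[C@H](CO[Si](C(C)C)(C(C)C)C(C)C)[C@@H](c1cc(OC)c(O[Si](C(C)C)(C(C)C)C(C)C)c(OC)c1)O
F2 | step 10 | methyl 3-{3-[(1S,2R)-1-[3,5-dimethoxy-4-(triisopropylsilyloxy)phenyl]-1-hydroxy-3-(triisopropylsilyloxy)propan-2-yl]-4-hydroxy-5-methoxyphenyl}propanoate | COC(=O)CCc1cc(OC)c(O)c(c1)[C@H](CO[Si](C(C)C)(C(C)C)C(C)C)[C@@H](c1cc(OC)c(O[Si](C(C)C)(C(C)C)C(C)C)c(OC)c1)O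
F3 | step 7 | (S)-4-benzyl-3-{(2S,3R)-3-[3,5-dimethoxy-4-(triisopropylsilyloxy)phenyl]-3-hydroxy-2-[3-methoxy-5-(3-methoxy-3-oxopropyl)-2-(trifluoromethylsulfonyloxy)phenyl]propanoyl}oxazolidin-2-one (anti, carbinol epimer of 16) | COC(=O)CCc1cc(OC)c(OS(=O)(=O)C(F)(F)F)c(c1)[C@H](C(=O)N1[C@@H](Cc2ccccc2)COC1=O)[C@@H](O)c1cc(OC)c(O[Si](C(C)C)(C(C)C)C(C)C)c(OC)c1
F4 | step 7 | (S)-4-benzyl-3-{(2S)-3-[3,5-dimethoxy-4-(triisopropylsilyloxy)phenyl]-2-[3-methoxy-5-(3-methoxy-3-oxopropyl)-2-(trifluoromethylsulfonyloxy)phenyl]-3-oxopropanoyl}oxazolidin-2-one | COC(=O)CCc1cc(OC)c(OS(=O)(=O)C(F)(F)F)c(c1)[C@H](C(=O)N1[C@@H](Cc2ccccc2)COC1=O)C(=O)c1cc(OC)c(O[Si](C(C)C)(C(C)C)C(C)C)c(OC)c1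
F5 | step 8 | (2S,3S)-3-[3,5-dimethoxy-4-(triisopropylsilyloxy)phenyl]-3-hydroxy-2-[3-methoxy-5-(3-methoxy-3-oxopropyl)-2-(trifluoromethylsulfonyloxy)phenyl]propanoic acid | COC(=O)CCc1cc(OC)c(OS(=O)(=O)C(F)(F)F)c(c1)[C@H](C(=O)O)[C@H](O)c1cc(OC)c(O[Si](C(C)C)(C(C)C)C(C)C)c(OC)c1
F6 | step 4 | methyl 3-[3-(2,3-dihydroxypropyl)-5-methoxy-4-(trifluoromethylsulfonyloxy)phenyl]propanoate (racemic) | COC(=O)CCc1cc(CC(O)CO)c(OS(=O)(=O)C(F)(F)F)c(OC)c1
A1 | alternative 1 | 2-{(E)-2-[4-(benzyloxy)-3,5-dimethoxyphenyl]ethenyl}-4-(1,3-dioxolan-2-yl)-6-methoxyphenol | O1CCOC1c1cc(OC)c(O)c(c1)/C=C/c1cc(OC)c(OCc2ccccc2)c(OC)c1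
A2 | alternative 1 | methyl (2S,3S)-2-[4-(benzyloxy)-3,5-dimethoxyphenyl]-5-(1,3-dioxolan-2-yl)-7-methoxy-2,3-dihydro-1-benzofuran-3-carboxylate (trans) | O1CCOC1c1cc(OC)c2c(c1)[C@H](C(=O)OC)[C@@H](c1cc(OC)c(OCc3ccccc3)c(OC)c1)O2
A3 | alternative 2 | methyl 3-{3-[2-(tert-butyldimethylsilyloxy)-1-(4-methylphenylsulfonyl)ethyl]-4-hydroxy-5-methoxyphenyl}propanoate (racemic) | COC(=O)CCc1cc(OC)c(O)c(c1)C(CO[Si](C)(C)C(C)(C)C)S(=O)(=O)c1ccc(C)cc1
A4 | alternative 2 | 6-[2-(tert-butyldimethylsilyloxy)ethylidene]-2-methoxy-4-(3-methoxy-3-oxopropyl)cyclohexa-2,4-dien-1-one (ortho-quinone methide, alkene geometry not defined) | COC(=O)CCC1=CC(=CCO[Si](C)(C)C(C)(C)C)C(=O)C(OC)=C1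
A5 | alternative 2 | 1-[4-(benzyloxy)-3,5-dimethoxybenzyl]-trans-2,5-dimethylthiolan-1-ium tetrafluoroborate (one enantiomer; thiolane stereocentres left unspecified in the SMILES of A5 and A6) | CC1CCC(C)[S+]1Cc1cc(OC)c(OCc2ccccc2)c(OC)c1.F[B-](F)(F)F
A6 | alternative 2 | benzylic ylide of A5 | CC1CCC(C)[S+]1[CH-]c1cc(OC)c(OCc2ccccc2)c(OC)c1
A7 | alternative 2 | methyl 3-[(2S,3R)-2-[4-(benzyloxy)-3,5-dimethoxyphenyl]-3-[(tert-butyldimethylsilyloxy)methyl]-7-methoxy-2,3-dihydro-1-benzofuran-5-yl]propanoate | COC(=O)CCc1cc(OC)c2c(c1)[C@H](CO[Si](C)(C)C(C)(C)C)[C@@H](c1cc(OC)c(OCc3ccccc3)c(OC)c1)O2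
A8 | alternative 3 | methyl 3-[(2R,3S)-2-[3,5-dimethoxy-4-(pivaloyloxy)phenyl]-8-methoxy-3-(methylsulfonyloxy)-3,4-dihydro-2H-chromen-6-yl]propanoate | COC(=O)CCc1cc(OC)c2c(c1)C[C@H](OS(C)(=O)=O)[C@@H](c1cc(OC)c(OC(=O)C(C)(C)C)c(OC)c1)O2
A9 | alternative 3 | methyl 3-[(2S,3R)-2-[3,5-dimethoxy-4-(pivaloyloxy)phenyl]-3-(hydroxymethyl)-7-methoxy-2,3-dihydro-1-benzofuran-5-yl]propanoate | COC(=O)CCc1cc(OC)c2c(c1)[C@H](CO)[C@@H](c1cc(OC)c(OC(=O)C(C)(C)C)c(OC)c1)O2
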